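**Retrosynthetic overview**

1. The strategy rests on C7, the benzylic CH(OAc) carbon: a single carbon bonded to C8 (the CH(CH3)–O–ring B methine), to C1 of ring A (3,4,5-trimethoxyphenyl) and to the acetoxy oxygen. A boron-bound CHCl carbenoid acquires exactly this pattern after two 1,2-shifts and C–B oxidation (ring B = 4-allyl-2,6-dimethoxyphenyl).
2. At C7: OAc ⇒ OH ⇒ C7–B (retentive oxidation); C7–C1 (ring A) ⇒ aryl Grignard reagent 10; C7–C8 ⇒ LiCHCl2 inserted into the C8–B bond of boronate 8.
3. Boronate 8 ⇒ invertive C8–O bond formation between the (1R)-1-chloroethyl boronate 5 and the ring-B phenoxide; 5 ⇒ methylboronate 3 + LiCHCl2; 3 ⇒ methylboronic acid + (S,S)-1,2-dicyclohexylethane-1,2-diol.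
4. One (S,S)-diol on boron sets C8 (step 2, inverted in step 3) and C7 (step 5); it is released in the oxidation.
5. Ring formation: none. Rings A and B are bought intact and no ring is closed at any stage.

Key step: step 5

Remark: the sense of induction assumed for the (S,S)-diol (R–B to (1R)-R–CHCl–B when Cl > R > B) is the established one for C2-symmetric diol boronic esters of this configuration; both homologations use it in the same sense.

**Route**

Step 1
Reactants: 1 methylboronic acid; 2 (1S,2S)-1,2-dicyclohexylethane-1,2-diol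
Product: 3 (4S,5S)-4,5-dicyclohexyl-2-methyl-1,3,2-dioxaborolane
Conditions: Et2O, rt; water removed by toluene azeotrope
Reagents that add atoms: none
Why: Boronic ester formation from a boronic acid and a 1,2-diol is driven to completion by removal of water and does not touch the two carbinol centres.

Step 2
Reactants: 3 (4S,5S)-4,5-dicyclohexyl-2-methyl-1,3,2-dioxaborolane
Product: 5 (4S,5S)-2-[(1R)-1-chloroethyl]-4,5-dicyclohexyl-1,3,2-dioxaborolane, via lithium (dichloromethyl)(methyl)borate 4 (not isolated)
Conditions: CH2Cl2, n-BuLi, THF, −100 °C; then 3; ZnCl2 (1 equiv), −100 °C → rt; pentane/sat. NH4Cl work-up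
Reagents that add atoms: (dichloromethyl)lithium, [Li]C(Cl)Cl, made in the flask from dichloromethane, ClCCl, and n-butyllithium, CCCC[Li]
Why: Matteson homologation: LiCHCl2 adds to boron and, with ZnCl2 assistance, methyl shifts from boron to carbon while the (S,S)-diol selects which diastereotopic chloride leaves, which should set the new centre as (1R).

Step 3
Reactants: 5 (4S,5S)-2-[(1R)-1-chloroethyl]-4,5-dicyclohexyl-1,3,2-dioxaborolane; 6 4-allyl-2,6-dimethoxyphenol
Product: 8 (4S,5S)-2-[(1S)-1-(4-allyl-2,6-dimethoxyphenoxy)ethyl]-4,5-dicyclohexyl-1,3,2-dioxaborolane, via sodium 4-allyl-2,6-dimethoxyphenoxide 7 (not isolated)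
Conditions: 6 (1.2 equiv), NaH (1.1 equiv), THF, 0 °C; then 5, THF/DMSO (4:1), rt
Reagents that add atoms: none
Why: Matteson substitution of an α-chloro boronic ester by an oxygen nucleophile: the phenoxide binds boron and the aryloxy oxygen shifts from boron to carbon anti to the departing chloride, so C8 should be inverted to (1S), the spatial sense the target needs (the descriptor becomes R once C7 replaces boron); phenol in excess over NaH leaves no strong base to isomerise the allyl group, and the low solubility of NaCl limits chloride-induced epimerisation of 5.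

Step 4
Reactants: 9 5-bromo-1,2,3-trimethoxybenzene
Product: 10 3,4,5-trimethoxyphenylmagnesium bromide (titrated THF solution)
Conditions: Mg turnings, I2 (cat.), THF, 45 °C
Reagents that add atoms: magnesium, [Mg]
Why: Grignard reagent formation by insertion of magnesium into the aryl C–Br bond; the three methyl ethers are inert.

Step 5
Reactants: 8 (4S,5S)-2-[(1S)-1-(4-allyl-2,6-dimethoxyphenoxy)ethyl]-4,5-dicyclohexyl-1,3,2-dioxaborolane; 10 3,4,5-trimethoxyphenylmagnesium bromide
Product: 14 (4S,5S)-2-[(1R,2R)-2-(4-allyl-2,6-dimethoxyphenoxy)-1-(3,4,5-trimethoxyphenyl)propyl]-4,5-dicyclohexyl-1,3,2-dioxaborolane, via lithium dichloromethyl borate 11 (not isolated), via α-chloro boronic ester 12 (not isolated), via bromomagnesium aryl borate 13 (not isolated)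
Conditions: CH2Cl2, n-BuLi, THF, −100 °C; then 8; ZnCl2 (3 equiv), −100 °C → rt; THF exchanged for pentane, LiCl/ZnCl2 filtered off under Ar; then 10 (1.3 equiv), THF, −78 °C → rt
Reagents that add atoms: (dichloromethyl)lithium, [Li]C(Cl)Cl, made in the flask from dichloromethane, ClCCl, and n-butyllithium, CCCC[Li]
Why: Matteson homologation followed by Grignard substitution, run as one telescoped operation: LiCHCl2 adds to boron of 8 to give borate 11, ZnCl2 promotes the 1,2-shift of C8 from boron to the carbenoid carbon with loss of one chloride (C7–C8 bond, C8 migrating with retention) to give chloride 12, and after the chloride salts are removed 10 adds to boron to give borate 13, whose aryl group shifts to C7 anti-periplanar to the remaining chloride (C7–C1 bond, inversion at C7). The closest known reaction type is this same two-stage chain extension of C2-symmetric diol boronic esters, established for α-benzyloxy substrates; the α-aryloxy case is an application to a new molecule. No ring is closed. The new stereocentre C7 is controlled by the (S,S)-diol, which fixes in the ZnCl2-bridged borate which of the two diastereotopic chlorides leaves, so that 12 should be (1R), and the invertive arylation then leaves boron where the acetoxy oxygen has to go, giving the threo (7R,8R) array. The step needs reagent control to prevail over the resident C8 centre and both 1,2-shifts to outrun β-elimination (or, in 11, direct expulsion) of the ring-B aryloxide; the first rests on the diol-dictated geometry of the rearranging borate, the second on chloride being by far the better leaving group, on forming both borates at low temperature and on using only a small excess of 10 once ZnCl2 has been removed. The allyl group and the aryl methyl ethers are inert to LiCHCl2 at −100 °C and to the Grignard reagent.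

Step 6
Reactants: 14 (4S,5S)-2-[(1R,2R)-2-(4-allyl-2,6-dimethoxyphenoxy)-1-(3,4,5-trimethoxyphenyl)propyl]-4,5-dicyclohexyl-1,3,2-dioxaborolane
Product: 15 (1R,2R)-2-(4-allyl-2,6-dimethoxyphenoxy)-1-(3,4,5-trimethoxyphenyl)propan-1-ol
Conditions: NaBO3·4H2O, THF/H2O (1:1), 0 °C → rt
Reagents that add atoms: sodium perborate, [Na+].[O-]OB=O (used as the tetrahydrate NaBO3·4H2O)
Why: Perborate oxidation of a boronic ester: the peroxy borate shifts C7 from boron to oxygen with retention, so the C–B bond should become the (7R) C–OH bond; the mildly basic medium and the speed of this shift are relied on to pre-empt β-elimination of the ring-B aryloxide, and the allyl alkene is not oxidised.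

Step 7
Reactants: 15 (1R,2R)-2-(4-allyl-2,6-dimethoxyphenoxy)-1-(3,4,5-trimethoxyphenyl)propan-1-ol
Product: 16 (1R,2R)-2-(4-allyl-2,6-dimethoxyphenoxy)-1-(3,4,5-trimethoxyphenyl)propyl acetate (CNP0117299.1)
Conditions: Ac2O, pyridine, DMAP (cat.), CH2Cl2, 0 °C → rt
Reagents that add atoms: acetic anhydride, CC(=O)OC(C)=O
Why: DMAP-catalysed O-acetylation of a secondary benzylic alcohol breaks no bond at C7 or C8, so the (7R,8R) configuration is carried into the target.

**Compound list**

1 | methylboronic acid | CB(O)O | starting material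
2 | (1S,2S)-1,2-dicyclohexylethane-1,2-diol | O[C@@H](C1CCCCC1)[C@@H](O)C1CCCCC1 | starting material
3 | (4S,5S)-4,5-dicyclohexyl-2-methyl-1,3,2-dioxaborolane | CB1O[C@@H](C2CCCCC2)[C@H](C2CCCCC2)O1 | intermediate
4 | lithium (4S,5S)-4,5-dicyclohexyl-2-(dichloromethyl)-2-methyl-1,3,2-dioxaborolan-2-uide | [Li+].C[B-]1(C(Cl)Cl)O[C@@H](C2CCCCC2)[C@H](C2CCCCC2)O1 | intermediate
5 | (4S,5S)-2-[(1R)-1-chloroethyl]-4,5-dicyclohexyl-1,3,2-dioxaborolane | C[C@H](Cl)B1O[C@@H](C2CCCCC2)[C@H](C2CCCCC2)O1 | intermediate
6 | 4-allyl-2,6-dimethoxyphenol | C=CCc1cc(OC)c(O)c(OC)c1 | starting material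
7 | sodium 4-allyl-2,6-dimethoxyphenoxide | [Na+].[O-]c1c(OC)cc(CC=C)cc1OC | intermediate
8 | (4S,5S)-2-[(1S)-1-(4-allyl-2,6-dimethoxyphenoxy)ethyl]-4,5-dicyclohexyl-1,3,2-dioxaborolane | C=CCc1cc(OC)c(O[C@H](C)B2O[C@@H](C3CCCCC3)[C@H](C3CCCCC3)O2)c(OC)c1 | intermediate
9 | 5-bromo-1,2,3-trimethoxybenzene | COc1cc(Br)cc(OC)c1OC | starting material
10 | 3,4,5-trimethoxyphenylmagnesium bromide | COc1cc([Mg]Br)cc(OC)c1OC | intermediate
11 | lithium (4S,5S)-2-[(1S)-1-(4-allyl-2,6-dimethoxyphenoxy)ethyl]-4,5-dicyclohexyl-2-(dichloromethyl)-1,3,2-dioxaborolan-2-uide | [Li+].C=CCc1cc(OC)c(O[C@H](C)[B-]2(C(Cl)Cl)O[C@@H](C3CCCCC3)[C@H](C3CCCCC3)O2)c(OC)c1 | intermediate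
12 | (4S,5S)-2-[(1R,2R)-2-(4-allyl-2,6-dimethoxyphenoxy)-1-chloropropyl]-4,5-dicyclohexyl-1,3,2-dioxaborolane | C=CCc1cc(OC)c(O[C@H](C)[C@H](Cl)B2O[C@@H](C3CCCCC3)[C@H](C3CCCCC3)O2)c(OC)c1 | intermediate
13 | bromomagnesium (4S,5S)-2-[(1R,2R)-2-(4-allyl-2,6-dimethoxyphenoxy)-1-chloropropyl]-4,5-dicyclohexyl-2-(3,4,5-trimethoxyphenyl)-1,3,2-dioxaborolan-2-uide | [Mg+]Br.C=CCc1cc(OC)c(O[C@H](C)[C@H](Cl)[B-]2(c3cc(OC)c(OC)c(OC)c3)O[C@@H](C3CCCCC3)[C@H](C3CCCCC3)O2)c(OC)c1 | intermediate
14 | (4S,5S)-2-[(1R,2R)-2-(4-allyl-2,6-dimethoxyphenoxy)-1-(3,4,5-trimethoxyphenyl)propyl]-4,5-dicyclohexyl-1,3,2-dioxaborolane | C=CCc1cc(OC)c(O[C@H](C)[C@H](B2O[C@@H](C3CCCCC3)[C@H](C3CCCCC3)O2)c2cc(OC)c(OC)c(OC)c2)c(OC)c1 | intermediate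
15 | (1R,2R)-2-(4-allyl-2,6-dimethoxyphenoxy)-1-(3,4,5-trimethoxyphenyl)propan-1-ol | C=CCc1cc(OC)c(O[C@H](C)[C@H](O)c2cc(OC)c(OC)c(OC)c2)c(OC)c1 | intermediate
16 | (1R,2R)-2-(4-allyl-2,6-dimethoxyphenoxy)-1-(3,4,5-trimethoxyphenyl)propyl acetate | C=CCc1cc(OC)c(O[C@H](C)[C@H](OC(C)=O)c2cc(OC)c(OC)c(OC)c2)c(OC)c1 | target

**Step count**

Total: 7 steps. Longest linear sequence: 6 steps (1, 2, 3, 5, 6, 7); step 4 is a one-step side branch.

**Steps most likely to fail**

Step 5. Once 10 has added to boron, borate 13 may fragment by loss of the ring-B aryloxide from C8 (β-elimination) faster than the aryl group shifts to C7, or the hindered boron may not take up the aryl nucleophile. The diol may also override the C8 centre only incompletely in the first shift. The fallback keeps the first migration and makes the C7–C1 bond by carbonyl addition. It sets out from 8: the LiCHCl2/ZnCl2 stage is run alone and chloride 12 is worked up (pentane/sat. NH4Cl). 12 is oxidised with 30% H2O2 in THF over NaH2PO4/Na2HPO4 buffer (pH 7–8, 0 °C), conditions under which an α-chloro boronic ester collapses to the aldehyde, here (R)-2-(4-allyl-2,6-dimethoxyphenoxy)propanal F1. Grignard reagent 10 is then added to F1 precomplexed with MgBr2·OEt2 in CH2Cl2/THF at −78 °C. The five-membered magnesium chelate between the carbonyl and aryloxy oxygens should direct the aryl group to the face that gives the threo alcohol. The fallback comes back to the route at 15, replacing steps 5 and 6.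

Step 3. The hindered, weakly nucleophilic 2,6-dimethoxyphenoxide may bind boron only slowly. The liberated chloride could then epimerise unreacted 5 (and with it C8), or loss of HCl to the vinylboronate could take over. The fallback makes the C8–O bond on a lactate and leaves boron out. It sets out from 6: a Mitsunobu reaction with ethyl (S)-lactate (PPh3, DIAD, THF, 0 °C → rt) should give, with inversion, ethyl (R)-2-(4-allyl-2,6-dimethoxyphenoxy)propanoate F2. Reduction with i-Bu2AlH (CH2Cl2, −78 °C) should stop at (R)-2-(4-allyl-2,6-dimethoxyphenoxy)propanal F1. Chelation-controlled addition of 10 (MgBr2·OEt2, CH2Cl2/THF, −78 °C) then leads to the threo alcohol. The fallback comes back to the route at 15, replacing steps 1–3, 5 and 6.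

Step 6. The peroxy borate formed from 14 may lose the ring-B aryloxide from C8 (β-elimination to the 1-arylpropene) instead of shifting C7 to oxygen, or attack at the dicyclohexyl-flanked boron may be too slow to compete. The fallback brings the C7 oxygen in as a ketone and sets C7 by hydride delivery. It sets out from 6: Williamson etherification with (S)-2-chloropropanoic acid (NaH, THF, reflux; inversion) should give (R)-2-(4-allyl-2,6-dimethoxyphenoxy)propanoic acid F3. Coupling with MeNH(OMe)·HCl (EDC·HCl, HOBt, i-Pr2NEt, CH2Cl2) gives (R)-2-(4-allyl-2,6-dimethoxyphenoxy)-N-methoxy-N-methylpropanamide F4. Addition of 10 (THF, 0 °C) gives (R)-2-(4-allyl-2,6-dimethoxyphenoxy)-1-(3,4,5-trimethoxyphenyl)propan-1-one F5. Reduction with the bulky, poorly chelating KBH(s-Bu)3 (THF, −78 °C) should follow the polar Felkin–Anh model, with the aryloxy group anti to the incoming hydride, and give the threo alcohol. The fallback comes back to the route at 15, replacing steps 1–3, 5 and 6.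

**Further compounds**

F1 | step 5 | (R)-2-(4-allyl-2,6-dimethoxyphenoxy)propanal | C=CCc1cc(OC)c(O[C@H](C)C=O)c(OC)c1
F2 | step 3 | ethyl (R)-2-(4-allyl-2,6-dimethoxyphenoxy)propanoate | C=CCc1cc(OC)c(O[C@H](C)C(=O)OCC)c(OC)c1
F3 | step 6 | (R)-2-(4-allyl-2,6-dimethoxyphenoxy)propanoic acid | C=CCc1cc(OC)c(O[C@H](C)C(=O)O)c(OC)c1
F4 | step 6 | (R)-2-(4-allyl-2,6-dimethoxyphenoxy)-N-methoxy-N-methylpropanamide | C=CCc1cc(OC)c(O[C@H](C)C(=O)N(C)OC)c(OC)c1
F5 | step 6 | (R)-2-(4-allyl-2,6-dimethoxyphenoxy)-1-(3,4,5-trimethoxyphenyl)propan-1-one | C=CCc1cc(OC)c(O[C@H](C)C(=O)c2cc(OC)c(OC)c(OC)c2)c(OC)c1
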